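The route rests on cutting the C2–C3 bond of ring C. The feature exploited is the β-aryloxy ketone unit O1–C2–C3–C4(=O), in which C2 carries ring B and both O1 and C4 sit on ring A. This unit is read as a rearranged cyclic acetal, with the ring B aldehyde carbon bridging the ring A phenol oxygen and the enol oxygen of the ortho-acyl group. A chiral-acid-catalysed 1,3 oxygen-to-carbon shift of a racemic 2-aryl-4-methylene-4H-1,3-benzodioxine (ring A fully substituted: 5,7-bis-OTBS, 6,8-diprenyl; ring B bis-OTBS) should form C2–C3, close ring C and fix C2 as S in one stereoconvergent operation. The acetal comes from salicylate acylal formation, cross-coupling prenylation and carbonyl methylenation.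

Key step: step 7

Remark: C2 of compounds 4–9 is racemic and is drawn without a descriptor; which antipode of the catalyst leads to the 2S product is to be fixed in a first screen.

Step 1
Reactants: 1 3,5-dihydroxybenzaldehyde
Product: 2 3,5-bis(tert-butyldimethylsilyloxy)benzaldehyde
Conditions: TBSCl (2.4 equiv), imidazole, DMF, rt
Reagents that add atoms: tert-butyldimethylsilyl chloride (TBSCl), CC(C)(C)[Si](C)(C)Cl
Why: Standard O-silylation of phenols with a silyl chloride and imidazole; the aldehyde is inert, and the ring B phenols must be capped before ring A is iodinated in step 3.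

Step 2
Reactants: 3 2,4,6-trihydroxybenzoic acid; 2 3,5-bis(tert-butyldimethylsilyloxy)benzaldehyde
Product: 4 rac-2-[3,5-bis(tert-butyldimethylsilyloxy)phenyl]-5,7-dihydroxy-4H-1,3-benzodioxin-4-one
Conditions: TFAA, TFA, 0 °C to rt; aq. NaHCO3 work-up
Reagents that add atoms: none
Why: Dehydrative acylal formation between a salicylic acid and a carbonyl compound (mixed-anhydride activation of the acid, hemiacetal formation at the ortho hydroxyl, lactonisation) is the standard entry to 1,3-benzodioxin-4-ones; the two ortho hydroxyls of 3 are equivalent, so one constitutional isomer should form, C2 arises racemic, and aryl silyl ethers should withstand the anhydrous acid.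

Step 3
Reactants: 4 rac-2-[3,5-bis(tert-butyldimethylsilyloxy)phenyl]-5,7-dihydroxy-4H-1,3-benzodioxin-4-one
Product: 5 rac-2-[3,5-bis(tert-butyldimethylsilyloxy)phenyl]-5,7-dihydroxy-6,8-diiodo-4H-1,3-benzodioxin-4-one
Conditions: NIS (2.1 equiv), DMF, 0 °C to rt, dark
Reagents that add atoms: N-iodosuccinimide (NIS), O=C1CCC(=O)N1I
Why: Electrophilic aromatic iodination of a free-phenol ring; C6 and C8 are the only open positions of ring A and each lies ortho or para to both hydroxyls, whereas the silylated ring B is far less reactive towards NIS without acid.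

Step 4
Reactants: 5 rac-2-[3,5-bis(tert-butyldimethylsilyloxy)phenyl]-5,7-dihydroxy-6,8-diiodo-4H-1,3-benzodioxin-4-one
Product: 6 rac-2-[3,5-bis(tert-butyldimethylsilyloxy)phenyl]-5,7-bis(tert-butyldimethylsilyloxy)-6,8-diiodo-4H-1,3-benzodioxin-4-one
Conditions: TBSOTf (3 equiv), 2,6-lutidine, CH2Cl2, 0 °C to rt
Reagents that add atoms: tert-butyldimethylsilyl triflate (TBSOTf), CC(C)(C)[Si](C)(C)OS(=O)(=O)C(F)(F)F
Why: O-silylation with a silyl triflate, which is reactive enough for the chelated 5-OH and the iodine-flanked, acidic 7-OH; capping these phenols before the coupling avoids protonolysis of the allylstannane.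

Step 5
Reactants: 6 rac-2-[3,5-bis(tert-butyldimethylsilyloxy)phenyl]-5,7-bis(tert-butyldimethylsilyloxy)-6,8-diiodo-4H-1,3-benzodioxin-4-one; 7 tributyl(3-methylbut-2-en-1-yl)stannane (Bu3SnCH2CH=CMe2)
Product: 8 rac-2-[3,5-bis(tert-butyldimethylsilyloxy)phenyl]-5,7-bis(tert-butyldimethylsilyloxy)-6,8-bis(3-methylbut-2-en-1-yl)-4H-1,3-benzodioxin-4-one
Conditions: 7 (3 equiv), Pd2(dba)3 (5 mol %), P(2-furyl)3, DMF, 80 °C
Reagents that add atoms: none
Why: Twofold Stille cross-coupling under zerovalent palladium; the allyl group should be delivered at its unsubstituted terminus (linear prenyl, favoured further by the flanked aryl positions), and the neutral, fluoride-free medium should spare the acylal and the aryl silyl ethers, which alkaline C-alkylation would not.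

Step 6
Reactants: 8 rac-2-[3,5-bis(tert-butyldimethylsilyloxy)phenyl]-5,7-bis(tert-butyldimethylsilyloxy)-6,8-bis(3-methylbut-2-en-1-yl)-4H-1,3-benzodioxin-4-one
Product: 9 rac-2-[3,5-bis(tert-butyldimethylsilyloxy)phenyl]-5,7-bis(tert-butyldimethylsilyloxy)-4-methylidene-6,8-bis(3-methylbut-2-en-1-yl)-4H-1,3-benzodioxine
Conditions: Cp2TiMe2 (3 equiv), toluene, 70 °C, dark; filtration through basic alumina (Et3N-doped eluent)
Reagents that add atoms: dimethyltitanocene (Cp2TiMe2), [CH3-].[CH3-].[Ti+4].c1cc[cH-]c1.c1cc[cH-]c1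
Why: Petasis methylenation, in which thermally formed Cp2Ti=CH2 converts the lactone carbonyl into the exocyclic enol ether, is the established access to 4-methylene-1,3-dioxanes; 8 has no enolisable or acidic hydrogen, trisubstituted olefins and aryl silyl ethers are inert, and base-buffered isolation should prevent premature, racemic rearrangement.

Step 7
Reactants: 9 rac-2-[3,5-bis(tert-butyldimethylsilyloxy)phenyl]-5,7-bis(tert-butyldimethylsilyloxy)-4-methylidene-6,8-bis(3-methylbut-2-en-1-yl)-4H-1,3-benzodioxine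
Product: 10 (2S)-2-[3,5-bis(tert-butyldimethylsilyloxy)phenyl]-5,7-bis(tert-butyldimethylsilyloxy)-6,8-bis(3-methylbut-2-en-1-yl)-2,3-dihydro-4H-chromen-4-one
Conditions: chiral imidodiphosphorimidate (IDPi) Brønsted acid with 3,3'-diaryl-BINOL backbone and N-triflyl core (5 mol %), 5 Å MS, toluene, −60 °C; Et3N quench
Reagents that add atoms: none
Why: Proposed new method: the strong, confined acid protonates the enol ether oxygen O3 of 9 and the C2–O3 bond ionises (C-protonation of the enol ether followed by loss of the aryl ketone leads to the same species), leaving a benzylic oxocarbenium ion at C2 that is stabilised by O1 and paired with the chiral anion, while the ortho-acyl group of ring A is set free as its enol; the enol carbon then adds to C2 and proton loss gives the C4 ketone, an overall 1,3 oxygen-to-carbon shift. The closest known reaction types are the Lewis-acid-promoted Petasis–Ferrier rearrangement of 4-methylene-1,3-dioxanes to tetrahydropyran-4-ones and the chiral phosphoric acid-catalysed aza-Petasis–Ferrier rearrangement of hemiaminal vinyl ethers. Ring C closes in a 6-(enolendo)-endo-trig mode, the O1=C2 oxocarbenium bond lying inside the new ring. C2 is set under catalyst control: the counteranion shields one face of the planar cation, and because both enantiomers of 9 give the same cation, the racemate should converge on one product. The step needs carbon rather than oxygen recombination and no diversion of the cation: O-return only regenerates 9 whereas C–C bond formation to the ketone is irreversible, C2 has no β-hydrogen, ring A has no free position for arylation, the prenyl olefins are far weaker nucleophiles than the enol, and every phenol is silylated.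

Step 8
Reactants: 10 (2S)-2-[3,5-bis(tert-butyldimethylsilyloxy)phenyl]-5,7-bis(tert-butyldimethylsilyloxy)-6,8-bis(3-methylbut-2-en-1-yl)-2,3-dihydro-4H-chromen-4-one
Product: 11 (2S)-2-(3,5-dihydroxyphenyl)-5,7-dihydroxy-6,8-bis(3-methylbut-2-en-1-yl)-2,3-dihydro-4H-chromen-4-one (CID26213315)
Conditions: TBAF (5 equiv), AcOH (5 equiv), THF, 0 °C to rt
Reagents that add atoms: none
Why: Fluoride cleavage of aryl silyl ethers; acetic acid protonates the phenoxides as they form, which should suppress E1cB opening of ring C to the chalcone (the path by which C2 would racemise), and no strong acid is present that could cyclise the ortho-prenyl phenols to chromans.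

Compound list
1 | 3,5-dihydroxybenzaldehyde | O=Cc1cc(O)cc(O)c1 | starting material
2 | 3,5-bis(tert-butyldimethylsilyloxy)benzaldehyde | O=Cc1cc(O[Si](C)(C)C(C)(C)C)cc(O[Si](C)(C)C(C)(C)C)c1 | intermediate
3 | 2,4,6-trihydroxybenzoic acid | O=C(O)c1c(O)cc(O)cc1O | starting material
4 | rac-2-[3,5-bis(tert-butyldimethylsilyloxy)phenyl]-5,7-dihydroxy-4H-1,3-benzodioxin-4-one | O=C1OC(c2cc(O[Si](C)(C)C(C)(C)C)cc(O[Si](C)(C)C(C)(C)C)c2)Oc2cc(O)cc(O)c21 | intermediate
5 | rac-2-[3,5-bis(tert-butyldimethylsilyloxy)phenyl]-5,7-dihydroxy-6,8-diiodo-4H-1,3-benzodioxin-4-one | O=C1OC(c2cc(O[Si](C)(C)C(C)(C)C)cc(O[Si](C)(C)C(C)(C)C)c2)Oc2c(I)c(O)c(I)c(O)c21 | intermediate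
6 | rac-2-[3,5-bis(tert-butyldimethylsilyloxy)phenyl]-5,7-bis(tert-butyldimethylsilyloxy)-6,8-diiodo-4H-1,3-benzodioxin-4-one | O=C1OC(c2cc(O[Si](C)(C)C(C)(C)C)cc(O[Si](C)(C)C(C)(C)C)c2)Oc2c(I)c(O[Si](C)(C)C(C)(C)C)c(I)c(O[Si](C)(C)C(C)(C)C)c21 | intermediate
7 | tributyl(3-methylbut-2-en-1-yl)stannane | CCCC[Sn](CCCC)(CCCC)CC=C(C)C | starting material
8 | rac-2-[3,5-bis(tert-butyldimethylsilyloxy)phenyl]-5,7-bis(tert-butyldimethylsilyloxy)-6,8-bis(3-methylbut-2-en-1-yl)-4H-1,3-benzodioxin-4-one | O=C1OC(c2cc(O[Si](C)(C)C(C)(C)C)cc(O[Si](C)(C)C(C)(C)C)c2)Oc2c(CC=C(C)C)c(O[Si](C)(C)C(C)(C)C)c(CC=C(C)C)c(O[Si](C)(C)C(C)(C)C)c21 | intermediate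
9 | rac-2-[3,5-bis(tert-butyldimethylsilyloxy)phenyl]-5,7-bis(tert-butyldimethylsilyloxy)-4-methylidene-6,8-bis(3-methylbut-2-en-1-yl)-4H-1,3-benzodioxine | C=C1OC(c2cc(O[Si](C)(C)C(C)(C)C)cc(O[Si](C)(C)C(C)(C)C)c2)Oc2c(CC=C(C)C)c(O[Si](C)(C)C(C)(C)C)c(CC=C(C)C)c(O[Si](C)(C)C(C)(C)C)c21 | intermediate
10 | (2S)-2-[3,5-bis(tert-butyldimethylsilyloxy)phenyl]-5,7-bis(tert-butyldimethylsilyloxy)-6,8-bis(3-methylbut-2-en-1-yl)-2,3-dihydro-4H-chromen-4-one | CC(C)=CCc1c(O[Si](C)(C)C(C)(C)C)c(CC=C(C)C)c2c(c1O[Si](C)(C)C(C)(C)C)C(=O)C[C@@H](c1cc(O[Si](C)(C)C(C)(C)C)cc(O[Si](C)(C)C(C)(C)C)c1)O2 | intermediate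
11 | (2S)-2-(3,5-dihydroxyphenyl)-5,7-dihydroxy-6,8-bis(3-methylbut-2-en-1-yl)-2,3-dihydro-4H-chromen-4-one | CC(C)=CCc1c(O)c(CC=C(C)C)c2c(c1O)C(=O)C[C@@H](c1cc(O)cc(O)c1)O2 | target

Total step count: 8
Longest linear sequence: 8 steps (1 → 2 → 4 → 5 → 6 → 8 → 9 → 10 → 11)

Steps most likely to fail

Step 7 (the new rearrangement). Ionisation may be sluggish in the crowded substrate, the ion pair may collapse with poor enantioface discrimination, the enol may tautomerise to the methyl ketone before the C–C bond forms, or traces of water may hydrolyse the acetal. The fallback uses known chemistry, sets out from 9 and returns at 10. Mild aqueous acid (PPTS, THF–H2O, rt) should cleave the enol acetal to 1-[2-hydroxy-4,6-bis(tert-butyldimethylsilyloxy)-3,5-bis(3-methylbut-2-en-1-yl)phenyl]ethan-1-one F1 and return aldehyde 2. Claisen–Schmidt condensation of F1 with 2 (LiN(SiMe3)2, THF, −78 °C to rt) should give (E)-1-[2-hydroxy-4,6-bis(tert-butyldimethylsilyloxy)-3,5-bis(3-methylbut-2-en-1-yl)phenyl]-3-[3,5-bis(tert-butyldimethylsilyloxy)phenyl]prop-2-en-1-one F2. Enantioselective intramolecular oxa-Michael addition of its free 2'-hydroxyl under a quinine- or quinidine-derived bifunctional thiourea (the pseudoenantiomer that favours 2S), with preparative HPLC on a chiral stationary phase to raise the enantiopurity, should then deliver 10.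

Step 5. The second coupling at the doubly flanked C6 position may stall, the allyl unit may transpose to the branched 1,1-dimethylallyl isomer, or protodeiodination may compete. The fallback sets out from 4 and returns at 8, bypassing steps 3–5. Direct C-alkylation of the free phloroglucinol-type ring with prenyl bromide and DBU in THF (0 °C to rt), as practised for acylphloroglucinols, should give rac-2-[3,5-bis(tert-butyldimethylsilyloxy)phenyl]-5,7-dihydroxy-6,8-bis(3-methylbut-2-en-1-yl)-4H-1,3-benzodioxin-4-one F3 after separation from O-prenyl ethers. This is shorter but expected to be less selective. Silylation of F3 (TBSOTf, 2,6-lutidine, CH2Cl2) then gives 8.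

Step 2. The activated aldehyde may alkylate the electron-rich ring of 3 at carbon instead of forming the acetal, acid 3 may decarboxylate in the acidic medium, or part of the ring B silyl ethers may be lost. The fallback sets out from 3 and returns at 4. Persilylation with HN(SiMe3)2 (cat. TMSCl, CH2Cl2, reflux) should give trimethylsilyl 2,4,6-tris(trimethylsilyloxy)benzoate F4. TMSOTf-catalysed silyl-transfer acetalisation of F4 with aldehyde 2 (CH2Cl2, −78 °C), the method used for 1,3-dioxan-4-ones from bis-silylated hydroxy acids, should give rac-2-[3,5-bis(tert-butyldimethylsilyloxy)phenyl]-5,7-bis(trimethylsilyloxy)-4H-1,3-benzodioxin-4-one F5. Methanolysis of the two labile aryl trimethylsilyl ethers (MeOH, citric acid, 0 °C) then gives 4.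

Further compounds
F1 | step 7 | 1-[2-hydroxy-4,6-bis(tert-butyldimethylsilyloxy)-3,5-bis(3-methylbut-2-en-1-yl)phenyl]ethan-1-one | CC(=O)c1c(O)c(CC=C(C)C)c(O[Si](C)(C)C(C)(C)C)c(CC=C(C)C)c1O[Si](C)(C)C(C)(C)C
F2 | step 7 | (E)-1-[2-hydroxy-4,6-bis(tert-butyldimethylsilyloxy)-3,5-bis(3-methylbut-2-en-1-yl)phenyl]-3-[3,5-bis(tert-butyldimethylsilyloxy)phenyl]prop-2-en-1-one | O=C(/C=C/c1cc(O[Si](C)(C)C(C)(C)C)cc(O[Si](C)(C)C(C)(C)C)c1)c1c(O)c(CC=C(C)C)c(O[Si](C)(C)C(C)(C)C)c(CC=C(C)C)c1O[Si](C)(C)C(C)(C)C
F3 | step 5 | rac-2-[3,5-bis(tert-butyldimethylsilyloxy)phenyl]-5,7-dihydroxy-6,8-bis(3-methylbut-2-en-1-yl)-4H-1,3-benzodioxin-4-one | O=C1OC(c2cc(O[Si](C)(C)C(C)(C)C)cc(O[Si](C)(C)C(C)(C)C)c2)Oc2c(CC=C(C)C)c(O)c(CC=C(C)C)c(O)c21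
F4 | step 2 | trimethylsilyl 2,4,6-tris(trimethylsilyloxy)benzoate | C[Si](C)(C)OC(=O)c1c(O[Si](C)(C)C)cc(O[Si](C)(C)C)cc1O[Si](C)(C)C
F5 | step 2 | rac-2-[3,5-bis(tert-butyldimethylsilyloxy)phenyl]-5,7-bis(trimethylsilyloxy)-4H-1,3-benzodioxin-4-one | O=C1OC(c2cc(O[Si](C)(C)C(C)(C)C)cc(O[Si](C)(C)C(C)(C)C)c2)Oc2cc(O[Si](C)(C)C)cc(O[Si](C)(C)C)c21
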